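## Structural features

Compound 25 is a bicyclo[3.3.1]nonane-2,4,9-trione. Ring A (C1–C2–C3–C4–C5–C9) is an enolised β-diketone and ring B (C1–C8–C7–C6–C5–C9) is a cyclohexanone; they share the bridgeheads C1 and C5 and the bridging ketone C9. C1 carries a (2R)-2-methylbutanoyl group, C3 a 3-hydroxy-3-methylbutyl chain, C5 and C7 one prenyl group each, and C8 two methyl groups. Three stereocentres (C1, C5, C7) lie in ring B, with the quaternary C8 wedged between C1 and C7; the C7 prenyl group is exo, that is cis to the C5 prenyl group and trans to the C2–C4 bridge. The fourth stereocentre is outside the rings, α to the C1 ketone. Because the bridge can span only one face of ring B, C1 and C5 are tied to each other: once C7 is fixed, only one relative relation (bridge trans to the C7 chain) is left to control, and the acyl stereocentre can be bought. Fragile features are the acidic ambident enol, the tertiary alcohol that can close onto that enol under acid, two acid- and oxidant-sensitive trisubstituted alkenes, the epimerisable acyl α-carbon, and the non-enolisable 1,3-dicarbonyl arrays around C9 that nucleophiles can cleave. The real difficulty is the crowded C1–C8–C7 sequence together with the need to tell the C3 chain from two prenyl groups. In ring B the C9 oxygen is 1,4 to C7 and 1,3 to C8, and C8 is the direct neighbour of C7; this is the pattern of a 2-silyloxydiene with two methyl groups on its terminus joined to an acrylate, and the key step uses it to form C5–C6 and C7–C8 and to set C7.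

## Logic of the disconnections

**25 ⇒ 23 (through 24).** No skeletal bond is cut; the O–CH3 bond at C2 and the O–Si bond of the side chain are put back. The free enol is acidic and ambident and the tertiary alcohol would be acylated or would cyclise, so both stay masked until the end. The gain is that every C–C bond is made on a neutral vinylogous ester. The demand is an unmasking without acid (ring closure of the alcohol onto the enol) and without a base strong enough to epimerise the acyl α-carbon.

**23 ⇒ 20 + 22 (22 from 21).** The exocyclic C1–C(=O) bond is cut. C1 is the only bridgehead that still bears hydrogen in 20 and a bridgehead carbanion cannot invert, so the configuration at C1 is not at stake. This removes the most hindered quaternary centre and the fourth stereocentre, which comes from purchased 21. The forward step needs a site-selective bridgehead metalation and an acyl transfer that is faster than α-deprotonation of 22.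

**20 ⇒ 16 + 18 (through 19); 16 ⇒ 15; 18 ⇒ 17.** The C3–CH2 bond is cut. C3 is an sp2 carbon between C2 and C4, so an iodide there can be coupled with a primary alkylborane that already carries the protected tertiary alcohol. The C3 chain is thereby told apart from the two prenyl groups without any selective alkene hydration. The demands are iodination at C3 and not at C1, coupling at a doubly flanked vinyl iodide, and a hydroboration that is finished on 18 before 16 is added.

**15 ⇒ 14 ⇒ 13 (13 from 11 through 12).** C1–C2 and C4–C5 are cut, taking out C2–C3–C4 as a malonyl unit. A three-carbon 1,3-bis-electrophile delivers ring A directly at the trione oxidation level, so ring A never has to be oxidised in the presence of prenyl alkenes. The bicycle collapses to a monocyclic enol ether and both bridgehead centres disappear, leaving C7 as the only ring stereocentre. The demand is that both acylations occur on carbon and on the face trans to the C7 chain.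

**11 ⇒ 10.** The bond between C5 and its prenyl CH2 is cut. The ketone is alkylated on the α-carbon remote from the gem-dimethyl group, which shields the other side. This leaves a 3,3,4-trisubstituted cyclohexanone with one stereocentre; the forward step needs kinetic regiocontrol only.

**10 ⇒ 8 (through 9) ⇒ 7 ⇒ 6.** The CH2–CH= bond of the C7 prenyl group is cut, and the CH2 is traced back to the carbonyl carbon of 6. The carbonyl group that activates the dienophile thus becomes the first carbon of the side chain. The demands are a substitution at a β-branched primary carbon and an enol ether that survives hydride and organometallic reagents, so that it serves as the protecting group of C9.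

**6 ⇒ 2 + 5.** C5–C6 and C7–C8 are cut. Ring B and its only independent stereocentre come from two achiral acyclic pieces in one catalytic step. The demands are regiocontrol, enantiofacial control, and a diene whose cis terminal methyl group makes it reluctant to react in a concerted way.

**2 ⇒ 1; 5 ⇒ 3 + 4.** An O–Si bond and an N–acyl bond are cut. The demand is enolisation of 1 on the methyl side and acylation of 3 without polymerisation of the acrylate.

## Other disconnections considered

**Alternative 1:** The cut removes C3 with its chain by breaking C2–C3 and C3–C4. It leads back to the bridged 1,2-diketone A1 (a bicyclo[3.2.1]octane-6,7,8-trione with ring B complete) and the diazoalkane A2. In the forward step Sc(OTf)3 (trivalent scandium) would activate one of the vicinal carbonyl groups, A2 would add through carbon, and a 1,2-shift of the neighbouring acyl carbon with loss of N2 would insert C3 and give the enolised trione A3.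
- In favour: ring A arrives at its final oxidation level with C3 already alkylated, so one step would do the work of steps 10, 11 and 13 of the chosen route. On convergence at C3 this plan is the better one. Addition to either carbonyl leads to the same A3 as long as the acyl carbon migrates.
- Against: migration of the bridgehead alkyl carbon and epoxide formation are competing channels, and their balance rests on migratory aptitude and not on anything adjustable in the substrate. A2 is a non-stabilised diazoalkane that must be generated and used cold. A1 is a strained trione that needs a two-carbon annulation and an oxidation, and C7 must be set before that.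
- Comparison: structurally the plan solves ring A only and leaves ring B where it was (the cycloaddition of the chosen plan could feed it). Mechanistically it trades two well-understood steps for one with an open selectivity question. In step count the saving at C3 is likely spent on A1, so the two plans should be about equal in length.

**Alternative 2:** The cut is C1–C2. The precursor is A4, the mono silyl enol ether of a 2-prenyl-2-propargyl-5,5-dimethylcyclohexane-1,3-dione. In the forward step [Au(NCMe)(P(t-Bu)2(biphenyl-2-yl))]SbF6 (monovalent gold) would activate the terminal alkyne and the enol ether carbon would attack the alkyne terminus in a 6-endo-dig closure to give A5.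
- In favour: the symmetric dione core supplies C6–C9 with the gem-dimethyl group at almost no cost. The ring closure is catalytic, neutral and atom-economical and should be more efficient than the double acylation of step 9; on that point this plan is the better one. Both bridgeheads are fixed as soon as C5 is.
- Against: the absolute configuration depends on telling apart two enantiotopic carbonyl groups whose flanking substituents (prenyl and propargyl) differ little in size. The C7 prenyl group must be added later next to the C6 carbonyl, which then has to be removed, and the exo orientation at C7 must be controlled at that stage. Ring A emerges as an alkene two oxidation levels too low, so C2 and C4 must be oxygenated in the presence of prenyl groups.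
- Comparison: structurally the chosen plan sets C7 first by catalyst and derives C5 and C1 from it, while this plan sets C5 first and derives C7. Mechanistically both rest on one catalytic enantio-determining step. In step count the chosen plan should be clearly shorter because ring A is formed at the right oxidation level and C7 needs no carbonyl removal.

**Alternative 3:** The cut is C1–C8. The precursor is A6, a 1,5-dimethoxycyclohexa-1,4-diene whose quaternary carbon carries a prenyl group and an epoxidised prenyl group. In the forward step Me3SiOTf would open the epoxide at its tertiary carbon and one of the two diastereotopic enol ethers would attack, closing ring B to give A7.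
- In favour: A6 should be reachable in very few steps, and a single reagent-controlled epoxidation supplies the only stereocentre. The cyclisation builds the quaternary C8, fixes C1 and C5 by group selection and leaves ring A as an enol ether at C4. In stereochemical economy and in the speed with which the bicycle is reached this plan is at least the equal of the chosen one.
- Against: C7 ends up bearing oxygen, not carbon. Exchanging it for an exo prenyl group means C–C bond formation at a hindered secondary centre next to a quaternary carbon, probably by a radical allylation and an alkene exchange. C2 still needs an allylic oxidation next to prenyl groups, and the C5 prenyl alkene can compete for the cation.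
- Comparison: structurally this plan is stronger for targets oxygenated at C7 and weaker here. Mechanistically a cation–alkene closure is less tolerant of spectator alkenes than the cycloaddition. In step count the fast start should be offset by the C7 exchange and the C2 oxidation.

Key step: step 3

Remark: 25 is an enolised β-diketone whose enol tautomers interconvert; the route aims at the trione whichever enol is drawn.
Remark: the ring B stereocentre is never touched after step 3; its descriptor changes (R in 6–8, S in 9 and 10, R from 11 on) only because the priorities of its neighbours change, and the same holds for C5 and C1 between 14 and 25.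
Remark: 21 and the (R,R) ligand are assumed to be bought as single enantiomers; the (R,R) ligand is the one that the square-planar chelate model assigns to the (R) adduct 6.

## Route

Step 1
Reactants: 1 mesityl oxide (4-methylpent-3-en-2-one)
Product: 2 4-methyl-2-(triisopropylsilyloxy)penta-1,3-diene
Conditions: LiN(i-Pr)2 (1.1 equiv), THF, −78 °C; then i-Pr3SiOTf, −78 °C to 0 °C
Reagents that add atoms: triisopropylsilyl trifluoromethanesulfonate CC(C)[Si](C(C)C)(C(C)C)OS(=O)(=O)C(F)(F)F
Why: Kinetic enolisation and O-silylation; the hindered amide removes a proton from the methyl ketone side and not from the γ-methyl groups, and the silyl triflate traps the cross-conjugated dienolate on oxygen. No stereocentre is formed.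

Step 2
Reactants: 3 oxazolidin-2-one; 4 acryloyl chloride
Product: 5 3-acryloyloxazolidin-2-one
Conditions: NaH, THF, 0 °C; then 4, −78 °C to 0 °C, 2,6-di-tert-butyl-4-methylphenol (trace)
Reagents that add atoms: none
Why: N-Acylation of the sodium salt of the carbamate with the acid chloride; the low temperature and the radical inhibitor should hold back polymerisation of the acrylate.

Step 3
Reactants: 2 4-methyl-2-(triisopropylsilyloxy)penta-1,3-diene; 5 3-acryloyloxazolidin-2-one
Product: 6 3-{[(1R)-2,2-dimethyl-4-(triisopropylsilyloxy)cyclohex-3-en-1-yl]carbonyl}oxazolidin-2-one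
Conditions: [Cu((R,R)-t-Bu-box)](SbF6)2 (10 mol %, made from CuCl2, 2,2'-(propane-2,2-diyl)bis[(4R)-4-tert-butyl-4,5-dihydrooxazole] and AgSbF6), 2 (1.5 equiv), 4 Å molecular sieves, CH2Cl2, −40 °C to 0 °C
Reagents that add atoms: none
Why: The imide binds the divalent copper centre through both carbonyl oxygens in a distorted square-planar chelate with the acryloyl group s-cis, which lowers its LUMO and puts one tert-butyl group over one face of the alkene. The CH2 terminus of 2, which has the largest HOMO coefficient of a 2-silyloxydiene, bonds to the β-carbon (C5–C6) and the dimethyl terminus to the α-carbon (C7–C8), either in one asynchronous [4+2] event or, because the cis methyl group disfavours the s-cis diene, by Mukaiyama–Michael addition followed by attack of the copper-bound enolate on the silyloxyallyl cation. The closest known reaction type is the bis(oxazoline)copper-catalysed Diels–Alder reaction of acryloyl oxazolidinones with oxygenated dienes. Ring B is closed as a cyclohexene by [4+2] cycloaddition or, in the stepwise case, by a 6-endo-trig attack of the enolate carbon on the CMe2 terminus. The only new stereocentre, C7, is set by the catalyst: in both pathways C7–C8 forms on the face remote from the tert-butyl group, which for the (R,R) ligand should be the Si face of the α-carbon and lead to the (R) configuration. The step needs regioselectivity, which the silyloxy group secures (C9 ends up 1,4 to C7), and enantiofacial selectivity, which the two-point binding of the imide secures. The bulky triisopropylsilyl group is kept on purpose because it slows silyl transfer to the imide, which would open a silicon-catalysed racemic channel, and because it lets the product enol ether protect C9 through steps 4 to 6.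

Step 4
Reactants: 6 3-{[(1R)-2,2-dimethyl-4-(triisopropylsilyloxy)cyclohex-3-en-1-yl]carbonyl}oxazolidin-2-one
Product: 7 [(1R)-2,2-dimethyl-4-(triisopropylsilyloxy)cyclohex-3-en-1-yl]methanol
Conditions: LiBH4, MeOH (1 equiv), THF, 0 °C
Reagents that add atoms: none
Why: Reductive cleavage of an N-acyl oxazolidinone; hydride attacks the exocyclic carbonyl, the carbamate leaves and the aldehyde is reduced further. The medium is not basic enough to epimerise C7 and the silyl enol ether is inert to borohydride.

Step 5
Reactants: 7 [(1R)-2,2-dimethyl-4-(triisopropylsilyloxy)cyclohex-3-en-1-yl]methanol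
Product: 8 [(1R)-2,2-dimethyl-4-(triisopropylsilyloxy)cyclohex-3-en-1-yl]methyl 4-methylbenzenesulfonate
Conditions: TsCl, Et3N, 4-(dimethylamino)pyridine (cat.), CH2Cl2, 0 °C to rt
Reagents that add atoms: 4-methylbenzenesulfonyl chloride Cc1ccc(cc1)S(=O)(=O)Cl
Why: Sulfonylation of a primary alcohol under basic conditions, which the acid-labile silyl enol ether tolerates.

Step 6
Reactants: 8 [(1R)-2,2-dimethyl-4-(triisopropylsilyloxy)cyclohex-3-en-1-yl]methyl 4-methylbenzenesulfonate
Product: 10 (4S)-3,3-dimethyl-4-(3-methylbut-2-en-1-yl)cyclohexan-1-one, via silyl enol ether 9 (not isolated)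
Conditions: Me2C=CHMgBr (3 equiv), CuI (10 mol %), THF, −20 °C to rt; then 1 M aqueous HCl, THF, rt
Reagents that add atoms: 2-methylprop-1-en-1-ylmagnesium bromide CC(C)=C[Mg]Br
Why: Copper-catalysed coupling of a primary sulfonate with an alkenyl Grignard reagent (substitution by the alkenylcuprate) completes the prenyl group, with the former imide carbon as its CH2. Dilute acid then hydrolyses the silyl enol ether by C-protonation, which should be much faster than hydration of the trisubstituted alkene.

Step 7
Reactants: 10 (4S)-3,3-dimethyl-4-(3-methylbut-2-en-1-yl)cyclohexan-1-one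
Product: 11 (4R)-5,5-dimethyl-2,4-bis(3-methylbut-2-en-1-yl)cyclohexan-1-one (both C2 epimers)
Conditions: LiN(i-Pr)2 (1.05 equiv), THF, −78 °C; then 1-bromo-3-methylbut-2-ene, −78 °C to 0 °C
Reagents that add atoms: 1-bromo-3-methylbut-2-ene CC(C)=CCBr
Why: Kinetic enolate alkylation; the base takes the proton from the methylene remote from the gem-dimethyl group, whose axial methyl shields the other α-position. The configuration at C2 is irrelevant because that carbon becomes sp2 in step 8.

Step 8
Reactants: 11 (4R)-5,5-dimethyl-2,4-bis(3-methylbut-2-en-1-yl)cyclohexan-1-one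
Product: 13 (4R)-1-methoxy-5,5-dimethyl-2,4-bis(3-methylbut-2-en-1-yl)cyclohex-1-ene (with its double-bond isomer), via dimethyl ketal 12 (not isolated)
Conditions: HC(OMe)3, p-toluenesulfonic acid (cat.), MeOH, rt; then concentrate and heat to 140 °C with removal of MeOH
Reagents that add atoms: trimethyl orthoformate COC(OC)OC
Why: Acid-catalysed ketalisation followed by loss of methanol gives the methyl enol ether, mainly the tetrasubstituted isomer. Both double-bond isomers lead to the same product in step 9, so the mixture is used as such.

Step 9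
Reactants: 13 (4R)-1-methoxy-5,5-dimethyl-2,4-bis(3-methylbut-2-en-1-yl)cyclohex-1-ene
Product: 14 (1R,5S,7R)-8,8-dimethyl-5,7-bis(3-methylbut-2-en-1-yl)bicyclo[3.3.1]nonane-2,4,9-trione (enolised)
Conditions: malonyl dichloride (1.5 equiv), Et2O, −20 °C to rt; then aqueous KOH, benzyltriethylammonium chloride, rt; acidify to pH 3
Reagents that add atoms: malonyl dichloride O=C(Cl)CC(=O)Cl
Why: Effenberger cyclisation; the enol ether carbon is C-acylated and the second acid chloride then acylates the other α-carbon of the ketone, forming C4–C5 and C1–C2 and closing ring A at the trione level. The first bond should form axially on the face anti to the equatorial C7 chain and the second can only form cis to the first, so the bridge ends up trans to the C7 prenyl group, which sets C5 and C1.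

Step 10
Reactants: 14 (1R,5S,7R)-8,8-dimethyl-5,7-bis(3-methylbut-2-en-1-yl)bicyclo[3.3.1]nonane-2,4,9-trione
Product: 15 (1R,5S,7R)-2-methoxy-8,8-dimethyl-5,7-bis(3-methylbut-2-en-1-yl)bicyclo[3.3.1]non-2-ene-4,9-dione
Conditions: HC(OMe)3, p-toluenesulfonic acid (cat.), MeOH, 50 °C
Reagents that add atoms: trimethyl orthoformate COC(OC)OC
Why: Acid-catalysed enol etherification of a vinylogous acid; the C2 oxygen lies next to the bridgehead C–H and is less hindered than the C4 oxygen next to the quaternary C5, so 15 should be the main isomer. Any C4-methoxy isomer would be separated and returned to 14 by hydrolysis.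

Step 11
Reactants: 15 (1R,5S,7R)-2-methoxy-8,8-dimethyl-5,7-bis(3-methylbut-2-en-1-yl)bicyclo[3.3.1]non-2-ene-4,9-dione
Product: 16 (1R,5R,7R)-3-iodo-2-methoxy-8,8-dimethyl-5,7-bis(3-methylbut-2-en-1-yl)bicyclo[3.3.1]non-2-ene-4,9-dione
Conditions: lithium 2,2,6,6-tetramethylpiperidide (1.3 equiv), THF, −78 °C; then I2, −78 °C
Reagents that add atoms: iodine II
Why: α-Lithiation of a vinylogous ester and iodine quench; the vinylic C3–H between the carbonyl and the methoxy-bearing carbon is the kinetically most acidic proton for this hindered amide. The vinyllithium should take up iodine faster than iodine reacts with the prenyl alkenes.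

Step 12
Reactants: 17 2-methylbut-3-en-2-ol
Product: 18 triethyl[(2-methylbut-3-en-2-yl)oxy]silane
Conditions: Et3SiOTf, 2,6-lutidine, CH2Cl2, 0 °C
Reagents that add atoms: triethylsilyl trifluoromethanesulfonate CC[Si](CC)(CC)OS(=O)(=O)C(F)(F)F
Why: Silylation of a tertiary alcohol, which needs the silyl triflate; the triethylsilyl ether is chosen to survive aqueous base and lithium amides and to fall to fluoride at the end.

Step 13
Reactants: 16 (1R,5R,7R)-3-iodo-2-methoxy-8,8-dimethyl-5,7-bis(3-methylbut-2-en-1-yl)bicyclo[3.3.1]non-2-ene-4,9-dione; 18 triethyl[(2-methylbut-3-en-2-yl)oxy]silane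
Product: 20 (1R,5R,7R)-2-methoxy-8,8-dimethyl-5,7-bis(3-methylbut-2-en-1-yl)-3-[3-methyl-3-(triethylsilyloxy)butyl]bicyclo[3.3.1]non-2-ene-4,9-dione, via B-alkyl-9-borabicyclononane 19 (not isolated)
Conditions: 18 (1.6 equiv), 9-BBN-H (1.5 equiv), THF, 0 °C to rt; then 16, PdCl2(dppf) (5 mol %, dppf = 1,1'-bis(diphenylphosphino)ferrocene), AsPh3, Cs2CO3, DMF–H2O, rt to 40 °C
Reagents that add atoms: none
Why: Anti-Markovnikov hydroboration of the monosubstituted alkene followed by B-alkyl Suzuki–Miyaura coupling with the α-iodo enone (oxidative addition at C–I, base-assisted transfer of the primary alkyl group, reductive elimination) forms the C3–CH2 bond. The alkene is used in slight excess over the borane, so no B–H is left to meet the prenyl groups of 16.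

Step 14
Reactants: 21 (2R)-2-methylbutanoic acid
Product: 22 (2R)-2-methylbutanoyl chloride
Conditions: (COCl)2, DMF (cat.), CH2Cl2, 0 °C to rt; volatiles removed, used at once
Reagents that add atoms: oxalyl chloride O=C(Cl)C(=O)Cl
Why: Acid chloride formation under chloroiminium catalysis; no base is present, so the α-stereocentre is not enolised.

Step 15
Reactants: 20 (1R,5R,7R)-2-methoxy-8,8-dimethyl-5,7-bis(3-methylbut-2-en-1-yl)-3-[3-methyl-3-(triethylsilyloxy)butyl]bicyclo[3.3.1]non-2-ene-4,9-dione; 22 (2R)-2-methylbutanoyl chloride
Product: 23 (1R,5S,7R)-2-methoxy-8,8-dimethyl-1-[(2R)-2-methylbutanoyl]-5,7-bis(3-methylbut-2-en-1-yl)-3-[3-methyl-3-(triethylsilyloxy)butyl]bicyclo[3.3.1]non-2-ene-4,9-dione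
Conditions: LiN(i-Pr)2 (1.5 equiv), THF, −78 °C; then transfer into 22 (3 equiv), THF, −78 °C
Reagents that add atoms: none
Why: Bridgehead lithiation and acylation; C1–H is the only acidic C–H left, and its anion is held by the inductive effect of the C9 ketone and by coordination to the C2 methoxy oxygen, a bridgehead enolate being geometrically impossible. The bridgehead organolithium cannot invert, so the acyl group takes the exo position, and direct addition–elimination at 22 leaves its α-stereocentre untouched.

Step 16
Reactants: 23 (1R,5S,7R)-2-methoxy-8,8-dimethyl-1-[(2R)-2-methylbutanoyl]-5,7-bis(3-methylbut-2-en-1-yl)-3-[3-methyl-3-(triethylsilyloxy)butyl]bicyclo[3.3.1]non-2-ene-4,9-dione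
Product: 25 (1S,5S,7R)-4-hydroxy-3-(3-hydroxy-3-methylbutyl)-8,8-dimethyl-1-[(2R)-2-methylbutanoyl]-5,7-bis(3-methylbut-2-en-1-yl)bicyclo[3.3.1]non-3-ene-2,9-dione, via triethylsilyl ether 24 (not isolated)
Conditions: LiCl (10 equiv), DMSO, 120 °C; then cool to rt, Bu4NF (THF), rt; work-up with pH 5 phosphate buffer
Reagents that add atoms: none
Why: Chloride cleaves the O–CH3 bond of the vinylogous ester by SN2 (Krapcho-type dealkylation) under nearly neutral conditions, and fluoride then removes the silyl ether. No acid is present to close the tertiary alcohol onto the enol and no strong base to epimerise the acyl α-carbon.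

## Compound list

1 | mesityl oxide (4-methylpent-3-en-2-one) | CC(=O)C=C(C)C | starting material
2 | 4-methyl-2-(triisopropylsilyloxy)penta-1,3-diene | C=C(O[Si](C(C)C)(C(C)C)C(C)C)C=C(C)C | intermediate
3 | oxazolidin-2-one | O=C1NCCO1 | starting material
4 | acryloyl chloride | C=CC(=O)Cl | starting material
5 | 3-acryloyloxazolidin-2-one | C=CC(=O)N1CCOC1=O | intermediate
6 | 3-{[(1R)-2,2-dimethyl-4-(triisopropylsilyloxy)cyclohex-3-en-1-yl]carbonyl}oxazolidin-2-one | O=C(N1CCOC1=O)[C@@H]2CCC(O[Si](C(C)C)(C(C)C)C(C)C)=CC2(C)C | intermediate
7 | [(1R)-2,2-dimethyl-4-(triisopropylsilyloxy)cyclohex-3-en-1-yl]methanol | OC[C@@H]1CCC(O[Si](C(C)C)(C(C)C)C(C)C)=CC1(C)C | intermediate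
8 | [(1R)-2,2-dimethyl-4-(triisopropylsilyloxy)cyclohex-3-en-1-yl]methyl 4-methylbenzenesulfonate | Cc1ccc(cc1)S(=O)(=O)OC[C@@H]2CCC(O[Si](C(C)C)(C(C)C)C(C)C)=CC2(C)C | intermediate
9 | {[(4S)-3,3-dimethyl-4-(3-methylbut-2-en-1-yl)cyclohex-1-en-1-yl]oxy}triisopropylsilane (formed in the flask) | CC(C)=CC[C@@H]1CCC(O[Si](C(C)C)(C(C)C)C(C)C)=CC1(C)C | intermediate
10 | (4S)-3,3-dimethyl-4-(3-methylbut-2-en-1-yl)cyclohexan-1-one | CC(C)=CC[C@@H]1CCC(=O)CC1(C)C | intermediate
11 | (4R)-5,5-dimethyl-2,4-bis(3-methylbut-2-en-1-yl)cyclohexan-1-one (both C2 epimers) | CC(C)=CCC1C[C@@H](CC=C(C)C)C(C)(C)CC1=O | intermediate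
12 | (4R)-1,1-dimethoxy-5,5-dimethyl-2,4-bis(3-methylbut-2-en-1-yl)cyclohexane (both C2 epimers, formed in the flask) | CC(C)=CCC1C[C@@H](CC=C(C)C)C(C)(C)CC1(OC)OC | intermediate
13 | (4R)-1-methoxy-5,5-dimethyl-2,4-bis(3-methylbut-2-en-1-yl)cyclohex-1-ene | COC1=C(CC=C(C)C)C[C@@H](CC=C(C)C)C(C)(C)C1 | intermediate
14 | (1R,5S,7R)-8,8-dimethyl-5,7-bis(3-methylbut-2-en-1-yl)bicyclo[3.3.1]nonane-2,4,9-trione (drawn as its 4-hydroxy-3-en-2-one enol) | [C@H]12C(=O)C=C(O)[C@](CC=C(C)C)(C[C@@H](CC=C(C)C)C1(C)C)C2=O | intermediate
15 | (1R,5S,7R)-2-methoxy-8,8-dimethyl-5,7-bis(3-methylbut-2-en-1-yl)bicyclo[3.3.1]non-2-ene-4,9-dione | [C@H]12C(OC)=CC(=O)[C@](CC=C(C)C)(C[C@@H](CC=C(C)C)C1(C)C)C2=O | intermediate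
16 | (1R,5R,7R)-3-iodo-2-methoxy-8,8-dimethyl-5,7-bis(3-methylbut-2-en-1-yl)bicyclo[3.3.1]non-2-ene-4,9-dione | [C@H]12C(OC)=C(I)C(=O)[C@](CC=C(C)C)(C[C@@H](CC=C(C)C)C1(C)C)C2=O | intermediate
17 | 2-methylbut-3-en-2-ol | C=CC(C)(C)O | starting material
18 | triethyl[(2-methylbut-3-en-2-yl)oxy]silane | C=CC(C)(C)O[Si](CC)(CC)CC | intermediate
19 | 9-[3-methyl-3-(triethylsilyloxy)butyl]-9-borabicyclo[3.3.1]nonane (formed in the flask) | CC[Si](CC)(CC)OC(C)(C)CCB1C2CCCC1CCC2 | intermediate
20 | (1R,5R,7R)-2-methoxy-8,8-dimethyl-5,7-bis(3-methylbut-2-en-1-yl)-3-[3-methyl-3-(triethylsilyloxy)butyl]bicyclo[3.3.1]non-2-ene-4,9-dione | [C@H]12C(OC)=C(CCC(C)(C)O[Si](CC)(CC)CC)C(=O)[C@](CC=C(C)C)(C[C@@H](CC=C(C)C)C1(C)C)C2=O | intermediate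
21 | (2R)-2-methylbutanoic acid | CC[C@@H](C)C(=O)O | starting material
22 | (2R)-2-methylbutanoyl chloride | CC[C@@H](C)C(=O)Cl | intermediate
23 | (1R,5S,7R)-2-methoxy-8,8-dimethyl-1-[(2R)-2-methylbutanoyl]-5,7-bis(3-methylbut-2-en-1-yl)-3-[3-methyl-3-(triethylsilyloxy)butyl]bicyclo[3.3.1]non-2-ene-4,9-dione | CC[C@@H](C)C(=O)[C@]12C(OC)=C(CCC(C)(C)O[Si](CC)(CC)CC)C(=O)[C@](CC=C(C)C)(C[C@@H](CC=C(C)C)C1(C)C)C2=O | intermediate
24 | (1S,5S,7R)-4-hydroxy-8,8-dimethyl-1-[(2R)-2-methylbutanoyl]-5,7-bis(3-methylbut-2-en-1-yl)-3-[3-methyl-3-(triethylsilyloxy)butyl]bicyclo[3.3.1]non-3-ene-2,9-dione (formed in the flask) | CC[C@@H](C)C(=O)[C@]12C(=O)C(CCC(C)(C)O[Si](CC)(CC)CC)=C(O)[C@](CC=C(C)C)(C[C@@H](CC=C(C)C)C1(C)C)C2=O | intermediate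
25 | (1S,5S,7R)-4-hydroxy-3-(3-hydroxy-3-methylbutyl)-8,8-dimethyl-1-[(2R)-2-methylbutanoyl]-5,7-bis(3-methylbut-2-en-1-yl)bicyclo[3.3.1]non-3-ene-2,9-dione | CC[C@@H](C)C(=O)[C@]12C(=O)C(CCC(C)(C)O)=C(O)[C@](CC=C(C)C)(C[C@@H](CC=C(C)C)C1(C)C)C2=O | target

## Step count and least certain steps

Total: 16 steps. Longest linear sequence: 13 steps (steps 1, 3 to 11, 13, 15 and 16, from 1 to 25).

**Step 3 (key step).** The cis methyl group may keep the diene out of the s-cis geometry, so that C–C bond formation stops after the first bond or is overtaken by desilylation of the diene. Enantiofacial control may also erode if ring closure happens off the metal or through a silicon-catalysed channel. The fallback moves the control from the catalyst to an auxiliary and sets out from 2 and 4. (4S)-4-Benzyloxazolidin-2-one is lithiated (n-BuLi) and acylated with 4 to give (4S)-3-acryloyl-4-benzyloxazolidin-2-one F1. F1 and 2 are combined with Et2AlCl in CH2Cl2 at −78 °C, where the benzyl group of the chelated s-cis imide should cover the Re face of the α-carbon, to give (4S)-4-benzyl-3-{[(1R)-2,2-dimethyl-4-(triisopropylsilyloxy)cyclohex-3-en-1-yl]carbonyl}oxazolidin-2-one F2. The diastereomers can be separated, and LiBH4 then releases the auxiliary and returns to the route at 7.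

**Step 9.** O-acylation of the enol ether and self-condensation of the acid chloride can outrun C-acylation, and the second, ring-closing acylation at the neopentyl C1 is slow, so material is diverted before the bicycle closes. The fallback builds ring A one bond at a time and sets out from 11.
- KH (equilibrating conditions) and propargyl bromide should alkylate the more substituted enolate axially, trans to the C7 chain, to give (2S,4R)-5,5-dimethyl-2,4-bis(3-methylbut-2-en-1-yl)-2-(prop-2-yn-1-yl)cyclohexan-1-one F5.
- t-BuMe2SiOTf and Et3N give tert-butyl{[(4R,6S)-3,3-dimethyl-4,6-bis(3-methylbut-2-en-1-yl)-6-(prop-2-yn-1-yl)cyclohex-1-en-1-yl]oxy}dimethylsilane F6.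
- [Au(NCMe)(P(t-Bu)2(biphenyl-2-yl))]SbF6 (monovalent gold) in wet acetone closes ring A by 6-endo-dig attack to give (1S,5S,7R)-8,8-dimethyl-5,7-bis(3-methylbut-2-en-1-yl)bicyclo[3.3.1]non-2-en-9-one F7.
- Allylic oxidation at C4 with CrO3 and 3,5-dimethylpyrazole gives (1S,5S,7R)-8,8-dimethyl-5,7-bis(3-methylbut-2-en-1-yl)bicyclo[3.3.1]non-2-ene-4,9-dione F8.
- H2O2 and NaOH give 2,3-epoxy-8,8-dimethyl-5,7-bis(3-methylbut-2-en-1-yl)bicyclo[3.3.1]nonane-4,9-dione F9.
- Pd(PPh3)4 (zerovalent palladium) with 1,2-bis(diphenylphosphino)ethane in hot toluene isomerises the epoxy ketone to the β-diketone and returns to the route at 14.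

This fallback is longer, and its allylic oxidation has to prefer the ring methylene over the prenyl groups, which is its own weak point.

**Step 6.** Substitution at the β-branched primary carbon may be slow enough for the Grignard reagent to attack at sulfur or to act as a base. The fallback reverses the polarity and sets out from 8. NaI in acetone gives {[(4R)-4-(iodomethyl)-3,3-dimethylcyclohex-1-en-1-yl]oxy}triisopropylsilane F3. Zinc dust and LiCl in THF give {[(1R)-2,2-dimethyl-4-(triisopropylsilyloxy)cyclohex-3-en-1-yl]methyl}zinc iodide F4. Negishi coupling of F4 with 1-bromo-2-methylprop-1-ene and Pd(PPh3)4 (zerovalent palladium) gives 9, and the acid treatment of step 6 returns to the route at 10.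

**Step 15.** The bridgehead anion is a strong, hindered base and may deprotonate 22 instead of adding to it; the resulting ketene pathway would return 20 and scramble the acyl α-stereocentre. The fallback replaces acyl substitution by carbonyl addition and oxidation and sets out from 20 and 22. LiAlH(O-t-Bu)3 at −78 °C reduces 22 to (2R)-2-methylbutanal F12, used at once. Lithiated 20 adds to F12 to give (1S,5S,7R)-1-[(2R)-1-hydroxy-2-methylbutyl]-2-methoxy-8,8-dimethyl-5,7-bis(3-methylbut-2-en-1-yl)-3-[3-methyl-3-(triethylsilyloxy)butyl]bicyclo[3.3.1]non-2-ene-4,9-dione F13 as a mixture of carbinol epimers. Dess–Martin periodinane then returns to the route at 23.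

**Step 13.** Transfer of the alkyl group to palladium at the doubly flanked C3 may be slow, so that loss of iodine by protonation or β-hydride loss from the alkylpalladium takes over. The fallback makes the bond as an sp2–sp bond and sets out from 16. Sonogashira coupling with 2-methylbut-3-yn-2-ol (PdCl2(PPh3)2, CuI, Et3N) gives (1R,5R,7R)-3-(3-hydroxy-3-methylbut-1-yn-1-yl)-2-methoxy-8,8-dimethyl-5,7-bis(3-methylbut-2-en-1-yl)bicyclo[3.3.1]non-2-ene-4,9-dione F10. Hydrogenation with RhCl(PPh3)3, which should leave trisubstituted and tetrasubstituted alkenes alone, gives (1R,5R,7R)-3-(3-hydroxy-3-methylbutyl)-2-methoxy-8,8-dimethyl-5,7-bis(3-methylbut-2-en-1-yl)bicyclo[3.3.1]non-2-ene-4,9-dione F11. Et3SiOTf and 2,6-lutidine then return to the route at 20.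

## Further compounds

F1 | step 3 | (4S)-3-acryloyl-4-benzyloxazolidin-2-one | C=CC(=O)N1[C@@H](Cc2ccccc2)COC1=O
F2 | step 3 | (4S)-4-benzyl-3-{[(1R)-2,2-dimethyl-4-(triisopropylsilyloxy)cyclohex-3-en-1-yl]carbonyl}oxazolidin-2-one | O=C([C@@H]1CCC(O[Si](C(C)C)(C(C)C)C(C)C)=CC1(C)C)N2[C@@H](Cc3ccccc3)COC2=O
F3 | step 6 | {[(4R)-4-(iodomethyl)-3,3-dimethylcyclohex-1-en-1-yl]oxy}triisopropylsilane | IC[C@@H]1CCC(O[Si](C(C)C)(C(C)C)C(C)C)=CC1(C)C
F4 | step 6 | {[(1R)-2,2-dimethyl-4-(triisopropylsilyloxy)cyclohex-3-en-1-yl]methyl}zinc iodide | I[Zn]C[C@@H]1CCC(O[Si](C(C)C)(C(C)C)C(C)C)=CC1(C)C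
F5 | step 9 | (2S,4R)-5,5-dimethyl-2,4-bis(3-methylbut-2-en-1-yl)-2-(prop-2-yn-1-yl)cyclohexan-1-one | C#CC[C@]1(CC=C(C)C)C[C@@H](CC=C(C)C)C(C)(C)CC1=O
F6 | step 9 | tert-butyl{[(4R,6S)-3,3-dimethyl-4,6-bis(3-methylbut-2-en-1-yl)-6-(prop-2-yn-1-yl)cyclohex-1-en-1-yl]oxy}dimethylsilane | C#CC[C@]1(CC=C(C)C)C[C@@H](CC=C(C)C)C(C)(C)C=C1O[Si](C)(C)C(C)(C)C
F7 | step 9 | (1S,5S,7R)-8,8-dimethyl-5,7-bis(3-methylbut-2-en-1-yl)bicyclo[3.3.1]non-2-en-9-one | [C@H]12C=CC[C@](CC=C(C)C)(C[C@@H](CC=C(C)C)C1(C)C)C2=O
F8 | step 9 | (1S,5S,7R)-8,8-dimethyl-5,7-bis(3-methylbut-2-en-1-yl)bicyclo[3.3.1]non-2-ene-4,9-dione | [C@H]12C=CC(=O)[C@](CC=C(C)C)(C[C@@H](CC=C(C)C)C1(C)C)C2=O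
F9 | step 9 | 2,3-epoxy-8,8-dimethyl-5,7-bis(3-methylbut-2-en-1-yl)bicyclo[3.3.1]nonane-4,9-dione (C1, C5 and C7 as in F8) | [C@H]12C3OC3C(=O)[C@](CC=C(C)C)(C[C@@H](CC=C(C)C)C1(C)C)C2=O
F10 | step 13 | (1R,5R,7R)-3-(3-hydroxy-3-methylbut-1-yn-1-yl)-2-methoxy-8,8-dimethyl-5,7-bis(3-methylbut-2-en-1-yl)bicyclo[3.3.1]non-2-ene-4,9-dione | [C@H]12C(OC)=C(C#CC(C)(C)O)C(=O)[C@](CC=C(C)C)(C[C@@H](CC=C(C)C)C1(C)C)C2=O
F11 | step 13 | (1R,5R,7R)-3-(3-hydroxy-3-methylbutyl)-2-methoxy-8,8-dimethyl-5,7-bis(3-methylbut-2-en-1-yl)bicyclo[3.3.1]non-2-ene-4,9-dione | [C@H]12C(OC)=C(CCC(C)(C)O)C(=O)[C@](CC=C(C)C)(C[C@@H](CC=C(C)C)C1(C)C)C2=O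
F12 | step 15 | (2R)-2-methylbutanal | CC[C@@H](C)C=O
F13 | step 15 | (1S,5S,7R)-1-[(2R)-1-hydroxy-2-methylbutyl]-2-methoxy-8,8-dimethyl-5,7-bis(3-methylbut-2-en-1-yl)-3-[3-methyl-3-(triethylsilyloxy)butyl]bicyclo[3.3.1]non-2-ene-4,9-dione (both carbinol epimers) | CC[C@@H](C)C(O)[C@]12C(OC)=C(CCC(C)(C)O[Si](CC)(CC)CC)C(=O)[C@](CC=C(C)C)(C[C@@H](CC=C(C)C)C1(C)C)C2=O
A1 | alternative 1 | 4,4-dimethyl-1,3-bis(3-methylbut-2-en-1-yl)bicyclo[3.2.1]octane-6,7,8-trione (configured as the target at the carbons that become C1, C5 and C7) | [C@H]12C(=O)C(=O)[C@](CC=C(C)C)(C[C@@H](CC=C(C)C)C1(C)C)C2=O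
A2 | alternative 1 | [(4-diazo-2-methylbutan-2-yl)oxy]triethylsilane | [N-]=[N+]=CCCC(C)(C)O[Si](CC)(CC)CC
A3 | alternative 1 | (1R,5S,7R)-4-hydroxy-8,8-dimethyl-5,7-bis(3-methylbut-2-en-1-yl)-3-[3-methyl-3-(triethylsilyloxy)butyl]bicyclo[3.3.1]non-3-ene-2,9-dione | [C@H]12C(=O)C(CCC(C)(C)O[Si](CC)(CC)CC)=C(O)[C@](CC=C(C)C)(C[C@@H](CC=C(C)C)C1(C)C)C2=O
A4 | alternative 2 | (2S)-3-(tert-butyldimethylsilyloxy)-5,5-dimethyl-2-(3-methylbut-2-en-1-yl)-2-(prop-2-yn-1-yl)cyclohex-3-en-1-one | C#CC[C@]1(CC=C(C)C)C(=O)CC(C)(C)C=C1O[Si](C)(C)C(C)(C)C
A5 | alternative 2 | (1S,5S)-8,8-dimethyl-5-(3-methylbut-2-en-1-yl)bicyclo[3.3.1]non-2-ene-6,9-dione | [C@H]12C=CC[C@](CC=C(C)C)(C(=O)CC1(C)C)C2=O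
A6 | alternative 3 | 6-{[(2R)-3,3-dimethyloxiran-2-yl]methyl}-1,5-dimethoxy-6-(3-methylbut-2-en-1-yl)cyclohexa-1,4-diene | COC1=CCC=C(OC)C1(CC=C(C)C)C[C@H]2OC2(C)C
A7 | alternative 3 | (1S,5S,7R)-7-hydroxy-4-methoxy-8,8-dimethyl-5-(3-methylbut-2-en-1-yl)bicyclo[3.3.1]non-3-en-9-one | [C@H]12CC=C(OC)[C@](CC=C(C)C)(C[C@@H](O)C1(C)C)C2=O
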